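**Plan**

- Retrosynthesis cuts, in order: the two C–CH3 bonds of the C7 carbinol (back to a methyl ester), the two aryl–allyl bonds and the biaryl bond, the tertiary O–aryl bond, and last the two ring bonds C4a–C8a and C5–C6 of the decalin.
- Decalin locants: C2 = carbon bearing the aryl ether and a CH3, C4a = quaternary fusion carbon with CH3, C7 = carbon bearing CMe2OH, C8a = fusion CH. With CO2Me at C7 and a C7=C8 double bond, ring B is a cyclohexene-1-carboxylate. That is the retron of a [4+2] between the diene C6=C7(CO2Me)–C8=C8a and the alkene C4a=C5. Because C1–C4 already bridge C8a and C4a, the cycloaddition is intramolecular and ring A forms with it.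
- Forward: a C10 chain is built from 5-methylhex-5-en-2-one (olefination, asymmetric epoxidation, hydride opening, oxidation, iodo-olefination) and capped with an acrylate unit by Stille coupling. One thermal intramolecular Diels–Alder reaction then closes rings A and B together.
- After ring formation: hydrogenation, desilylation, O-arylation with a diaryliodonium salt, biaryl coupling, aryl allylation, methyl Grignard addition.
- Stereochemistry: C2 (R) from the Sharpless epoxidation. C4a and C8a come from the cycloaddition under control of C2 (chair tether, CH3 equatorial, oxygen axial, trans fusion). C7 comes from hydrogenation anti to the angular methyl, which is also the thermodynamically preferred equatorial ester.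

Key step: step 10

Note: the locants C1–C8a used in the discussion are those defined above. The systematic names of the bicyclic esters number the ring from the carboxyl-bearing carbon, so C7 of the discussion is C2 of those names and vice versa. The change of the C8a descriptor from R (compound 15) to S (compound 16 onward) is a CIP priority change only, not an inversion.

**Route**

Step 1
Reactants: 1 5-methylhex-5-en-2-one; 2 triethyl phosphonoacetate
Product: 3 ethyl (2E)-3,7-dimethylocta-2,7-dienoate
Conditions: NaH, THF, 0 °C to reflux; E isomer separated by chromatography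
Reagents that add atoms: none
Why: Horner–Wadsworth–Emmons olefination of the methyl ketone should give the trisubstituted enoate with the E isomer (chain trans to the ester) predominating, the minor Z isomer being removed at this stage.

Step 2
Reactants: 3 ethyl (2E)-3,7-dimethylocta-2,7-dienoate
Product: 5 (2E)-3,7-dimethylocta-2,7-dien-1-ol, via (2E)-3,7-dimethylocta-2,7-dienal 4 (not isolated)
Conditions: i-Bu2AlH, CH2Cl2, −78 to 0 °C
Reagents that add atoms: none
Why: Ester reduction with an aluminium hydride proceeds by 1,2-delivery of hydride through the aldehyde to the allylic alcohol and leaves both C=C bonds untouched.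

Step 3
Reactants: 5 (2E)-3,7-dimethylocta-2,7-dien-1-ol
Product: 6 [(2R,3R)-3-methyl-3-(3-methylbut-3-en-1-yl)oxiran-2-yl]methanol
Conditions: Ti(OiPr)4 (cat.), D-(−)-diethyl tartrate (cat.), t-BuOOH, 4 Å MS, CH2Cl2, −20 °C
Reagents that add atoms: tert-butyl hydroperoxide, CC(C)(C)OO
Why: Sharpless asymmetric epoxidation: the titanium tartrate complex binds the allylic hydroxyl and delivers oxygen to one face of the proximal alkene only (the remote 1,1-disubstituted alkene has no directing group), and the D-(−)-tartrate should give the (2R,3R)-epoxide, which fixes the future C2 centre.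

Step 4
Reactants: 6 [(2R,3R)-3-methyl-3-(3-methylbut-3-en-1-yl)oxiran-2-yl]methanol
Product: 7 (3R)-3,7-dimethyloct-7-ene-1,3-diol
Conditions: NaAlH2(OCH2CH2OMe)2, THF, 0 °C to rt
Reagents that add atoms: none
Why: Regioselective reductive opening of a 2,3-epoxy alcohol: the aluminate held on the primary oxygen delivers hydride internally to the secondary oxirane carbon, so the tertiary C–O bond and its configuration are retained in the 1,3-diol.

Step 5
Reactants: 7 (3R)-3,7-dimethyloct-7-ene-1,3-diol
Product: 9 (3R)-3,7-dimethyl-1,3-bis(triethylsilyloxy)oct-7-ene, via (3R)-3,7-dimethyl-1-(triethylsilyloxy)oct-7-en-3-ol 8 (not isolated)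
Conditions: Et3SiOTf, 2,6-lutidine, CH2Cl2, −78 to 0 °C
Reagents that add atoms: triethylsilyl trifluoromethanesulfonate, CC[Si](CC)(CC)OS(=O)(=O)C(F)(F)F
Why: Silylation with a silyl triflate, which is reactive enough to cap the tertiary hydroxyl after the primary one; no stereocentre is involved.

Step 6
Reactants: 9 (3R)-3,7-dimethyl-1,3-bis(triethylsilyloxy)oct-7-ene
Product: 10 (3R)-3,7-dimethyl-3-(triethylsilyloxy)oct-7-enal
Conditions: (COCl)2, DMSO, CH2Cl2, −78 to −40 °C; then Et3N
Reagents that add atoms: none
Why: Swern oxidation applied directly to the silyl ether: activated DMSO cleaves only the unhindered primary O–Si bond and oxidises that carbon to the aldehyde, while the tertiary silyl ether is too hindered to react.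

Step 7
Reactants: 10 (3R)-3,7-dimethyl-3-(triethylsilyloxy)oct-7-enal
Product: 11 triethyl{[(1E,4R)-1-iodo-4,7-dimethylocta-1,7-dien-4-yl]oxy}silane
Conditions: CrCl2, CHI3, dioxane/THF, 0 °C to rt
Reagents that add atoms: iodoform, IC(I)I
Why: Takai olefination: the geminal dichromium species from iodoform adds to the aldehyde and eliminates to the (E)-iodoalkene under nearly neutral conditions that spare the β-silyloxy group.

Step 8
Reactants: 12 methyl propiolate
Product: 13 methyl 2-(tributylstannyl)prop-2-enoate
Conditions: Bu3SnH, Pd(PPh3)4 (cat.), THF, 0 °C to rt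
Reagents that add atoms: tributyltin hydride, CCCC[SnH](CCCC)CCCC
Why: Palladium-catalysed hydrostannation of an alkynoate: syn addition of Sn–H with tin placed on the α-carbon should give the α-stannyl acrylate as the main regioisomer.

Step 9
Reactants: 11 triethyl{[(1E,4R)-1-iodo-4,7-dimethylocta-1,7-dien-4-yl]oxy}silane; 13 methyl 2-(tributylstannyl)prop-2-enoate
Product: 14 methyl (3E,6R)-6,9-dimethyl-2-methylidene-6-(triethylsilyloxy)deca-3,9-dienoate
Conditions: Pd(PPh3)4 (cat.), CuI (cat.), DMF, rt, dark; product kept cold and dilute with BHT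
Reagents that add atoms: none
Why: Stille cross-coupling, accelerated by CuI, joins the two sp2 carbons with retention of the E geometry of the iodoalkene under neutral conditions that the silyl ether and the diene ester tolerate.

Step 10
Reactants: 14 methyl (3E,6R)-6,9-dimethyl-2-methylidene-6-(triethylsilyloxy)deca-3,9-dienoate
Product: 15 methyl (4aS,7R,8aR)-4a,7-dimethyl-7-(triethylsilyloxy)-3,4,4a,5,6,7,8,8a-octahydronaphthalene-2-carboxylate
Conditions: toluene (0.005 M), BHT (cat.), 190 °C, sealed tube
Reagents that add atoms: none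
Why: Thermal intramolecular Diels–Alder reaction with inverse electron demand: the electron-poor diene C6=C7(CO2Me)–C8=C8a and the electron-rich 1,1-disubstituted alkene C4a=C5 combine in a concerted but asynchronous [4+2], the C5–C6 bond to the acrylate β-carbon running ahead of the C4a–C8a bond. The closest known reaction types are the thermal cyclisation of 1,7,9-decatrienes to octalins and the inverse-demand cycloadditions of 2-alkoxycarbonyl-1,3-dienes. Both new σ-bonds lie in ring B, which is the six-membered cycloadduct ring proper; ring A (C1, C2, C3, C4, C4a, C8a) closes simultaneously as a six-membered carbocycle because the tether atoms C1–C4 link the diene terminus C8a to the alkene carbon C4a. C8a is set trans to the C4a methyl by the tether-exo transition state with a chair tether and the E diene, and both centres are set relative to C2 by the chair that keeps C2–CH3 equatorial and the smaller OSiEt3 axial. The step needs intramolecular over intermolecular reaction (high dilution, inhibitor, gem-dialkyl effect of the quaternary C2) and trans over cis fusion (the cis transition state must place the diene arm syn-axial to a C2 substituent, which a quaternary C2 makes unavoidable). It also needs the correct face, which rests only on the equatorial preference of CH3 over OSiEt3, so the trans adduct with the opposite ring-fusion configuration is the expected minor diastereomer and is removed by chromatography.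

Step 11
Reactants: 15 methyl (4aS,7R,8aR)-4a,7-dimethyl-7-(triethylsilyloxy)-3,4,4a,5,6,7,8,8a-octahydronaphthalene-2-carboxylate
Product: 16 methyl (2R,4aS,7R,8aS)-4a,7-dimethyl-7-(triethylsilyloxy)decahydronaphthalene-2-carboxylate
Conditions: H2 (1 atm), Pd/C, EtOAc, rt
Reagents that add atoms: none
Why: Heterogeneous catalytic hydrogenation of the trisubstituted enoate: hydrogen is delivered syn from the face opposite the axial angular methyl (the H8a face), which places the C7 ester equatorial, the same epimer that base equilibration of this enolisable centre would favour.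

Step 12
Reactants: 16 methyl (2R,4aS,7R,8aS)-4a,7-dimethyl-7-(triethylsilyloxy)decahydronaphthalene-2-carboxylate
Product: 17 methyl (2R,4aS,7R,8aS)-7-hydroxy-4a,7-dimethyldecahydronaphthalene-2-carboxylate
Conditions: Bu4NF, THF, rt
Reagents that add atoms: none
Why: Fluoride-mediated desilylation, driven by the strong Si–F bond, frees the tertiary alcohol without touching the ester or any stereocentre.

Step 13
Reactants: 18 2-bromo-4-chloro-1-iodobenzene
Product: 20 (2-bromo-4-chlorophenyl)(2,4,6-trimethoxyphenyl)iodonium 4-methylbenzenesulfonate, via 2-bromo-4-chloro-1-[hydroxy(tosyloxy)iodo]benzene 19 (not isolated)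
Conditions: mCPBA, TsOH·H2O, MeCN, 77 °C; then 1,3,5-trimethoxybenzene, rt
Reagents that add atoms: 1,3,5-trimethoxybenzene, COc1cc(OC)cc(OC)c1; 4-methylbenzenesulfonic acid monohydrate, Cc1ccc(S(=O)(=O)O)cc1.O; 3-chloroperoxybenzoic acid (oxygen of 19 only), OOC(=O)c1cccc(Cl)c1
Why: One-pot diaryliodonium salt synthesis: oxidation of the iodoarene to the trivalent-iodine tosylate followed by electrophilic aromatic substitution on 1,3,5-trimethoxybenzene gives the unsymmetrical salt, in which the electron-rich trimethoxyphenyl group is the ligand that is not transferred.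

Step 14
Reactants: 17 methyl (2R,4aS,7R,8aS)-7-hydroxy-4a,7-dimethyldecahydronaphthalene-2-carboxylate; 20 (2-bromo-4-chlorophenyl)(2,4,6-trimethoxyphenyl)iodonium 4-methylbenzenesulfonate
Product: 21 methyl (2R,4aS,7R,8aS)-7-(2-bromo-4-chlorophenoxy)-4a,7-dimethyldecahydronaphthalene-2-carboxylate
Conditions: NaH, toluene, 0 °C to rt
Reagents that add atoms: none
Why: Metal-free O-arylation of a tertiary alkoxide with a diaryliodonium salt: the alkoxide binds trivalent iodine and ligand coupling transfers the more electron-poor, ortho-substituted aryl group to oxygen, so the C2–O bond and its configuration are never broken.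

Step 15
Reactants: 22 1-(allyloxy)-4-bromobenzene
Product: 24 2-allyl-4-bromophenol, via 6-allyl-4-bromocyclohexa-2,4-dien-1-one 23 (not isolated)
Conditions: PhNEt2, 200 °C
Reagents that add atoms: none
Why: Aromatic Claisen rearrangement: a concerted [3,3]-sigmatropic shift to the ortho position (both ortho sites are equivalent and the para site is blocked) followed by tautomerisation of the dienone to the phenol.

Step 16
Reactants: 24 2-allyl-4-bromophenol
Product: 25 2-allyl-4-(4,4,5,5-tetramethyl-1,3,2-dioxaborolan-2-yl)phenol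
Conditions: B2pin2, Pd(dppf)Cl2 (cat.), KOAc, dioxane, 85 °C
Reagents that add atoms: bis(pinacolato)diboron, CC1(C)OB(B2OC(C)(C)C(C)(C)O2)OC1(C)C
Why: Miyaura borylation of the aryl bromide with a weak acetate base, which tolerates the free phenol and leaves the allyl group in place.

Step 17
Reactants: 21 methyl (2R,4aS,7R,8aS)-7-(2-bromo-4-chlorophenoxy)-4a,7-dimethyldecahydronaphthalene-2-carboxylate; 25 2-allyl-4-(4,4,5,5-tetramethyl-1,3,2-dioxaborolan-2-yl)phenol
Product: 26 methyl (2R,4aS,7R,8aS)-7-{[3'-allyl-5-chloro-4'-hydroxy-(1,1'-biphenyl)-2-yl]oxy}-4a,7-dimethyldecahydronaphthalene-2-carboxylate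
Conditions: Pd(dppf)Cl2 (cat.), K2CO3, dioxane/H2O, 80 °C
Reagents that add atoms: none
Why: Suzuki–Miyaura coupling that is chemoselective for the C–Br bond over the C–Cl bond with a bisphosphine palladium catalyst and forms the biaryl bond ortho to the ether oxygen.

Step 18
Reactants: 26 methyl (2R,4aS,7R,8aS)-7-{[3'-allyl-5-chloro-4'-hydroxy-(1,1'-biphenyl)-2-yl]oxy}-4a,7-dimethyldecahydronaphthalene-2-carboxylate
Product: 27 methyl (2R,4aS,7R,8aS)-7-{[3',5-diallyl-4'-hydroxy-(1,1'-biphenyl)-2-yl]oxy}-4a,7-dimethyldecahydronaphthalene-2-carboxylate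
Conditions: allylB(pin), Pd(OAc)2 (cat.), SPhos, K3PO4, THF/H2O, 60 °C
Reagents that add atoms: allylboronic acid pinacol ester, C=CCB1OC(C)(C)C(C)(C)O1
Why: Suzuki–Miyaura allylation of the aryl chloride, whose oxidative addition is enabled by the electron-rich biaryl phosphine, installs the second allyl group at a temperature low enough to avoid migration of the allyl double bonds into conjugation.

Step 19
Reactants: 27 methyl (2R,4aS,7R,8aS)-7-{[3',5-diallyl-4'-hydroxy-(1,1'-biphenyl)-2-yl]oxy}-4a,7-dimethyldecahydronaphthalene-2-carboxylate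
Product: 29 2-[(2R,4aS,7R,8aS)-7-{[3',5-diallyl-4'-hydroxy-(1,1'-biphenyl)-2-yl]oxy}-4a,7-dimethyldecahydronaphthalen-2-yl]propan-2-ol, via C7 methyl ketone 28 (not isolated)
Conditions: MeMgBr (excess), THF, 0 °C to rt; aq. NH4Cl
Reagents that add atoms: methylmagnesium bromide, C[Mg]Br
Why: Double Grignard addition to the methyl ester through the ketone gives the dimethyl carbinol, one further equivalent being consumed by the phenol; the equatorial C7 configuration is retained because it is the stable epimer and the basic aryl tert-alkyl ether sees no acid.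

**Compound list**

1 | 5-methylhex-5-en-2-one | CC(=O)CCC(C)=C | starting material
2 | triethyl phosphonoacetate | CCOC(=O)CP(=O)(OCC)OCC | starting material
3 | ethyl (2E)-3,7-dimethylocta-2,7-dienoate | C=C(C)CC/C(C)=C/C(=O)OCC | intermediate
4 | (2E)-3,7-dimethylocta-2,7-dienal | C=C(C)CC/C(C)=C/C=O | intermediate (not isolated)
5 | (2E)-3,7-dimethylocta-2,7-dien-1-ol | C=C(C)CC/C(C)=C/CO | intermediate
6 | [(2R,3R)-3-methyl-3-(3-methylbut-3-en-1-yl)oxiran-2-yl]methanol | OC[C@H]1O[C@]1(C)CCC(C)=C | intermediate
7 | (3R)-3,7-dimethyloct-7-ene-1,3-diol | OCC[C@](C)(O)CCC(C)=C | intermediate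
8 | (3R)-3,7-dimethyl-1-(triethylsilyloxy)oct-7-en-3-ol | CC[Si](CC)(CC)OCC[C@](C)(O)CCC(C)=C | intermediate (not isolated)
9 | (3R)-3,7-dimethyl-1,3-bis(triethylsilyloxy)oct-7-ene | CC[Si](CC)(CC)OCC[C@](C)(O[Si](CC)(CC)CC)CCC(C)=C | intermediate
10 | (3R)-3,7-dimethyl-3-(triethylsilyloxy)oct-7-enal | O=CC[C@](C)(O[Si](CC)(CC)CC)CCC(C)=C | intermediate
11 | triethyl{[(1E,4R)-1-iodo-4,7-dimethylocta-1,7-dien-4-yl]oxy}silane | I/C=C/C[C@](C)(O[Si](CC)(CC)CC)CCC(C)=C | intermediate
12 | methyl propiolate | C#CC(=O)OC | starting material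
13 | methyl 2-(tributylstannyl)prop-2-enoate | C=C(C(=O)OC)[Sn](CCCC)(CCCC)CCCC | intermediate
14 | methyl (3E,6R)-6,9-dimethyl-2-methylidene-6-(triethylsilyloxy)deca-3,9-dienoate | C=C(C(=O)OC)/C=C/C[C@](C)(O[Si](CC)(CC)CC)CCC(C)=C | intermediate
15 | methyl (4aS,7R,8aR)-4a,7-dimethyl-7-(triethylsilyloxy)-3,4,4a,5,6,7,8,8a-octahydronaphthalene-2-carboxylate (trans-fused, silyloxy group syn to H8a) | CC[Si](CC)(CC)O[C@]1(C)CC[C@]2(C)CCC(C(=O)OC)=C[C@H]2C1 | intermediate
16 | methyl (2R,4aS,7R,8aS)-4a,7-dimethyl-7-(triethylsilyloxy)decahydronaphthalene-2-carboxylate | CC[Si](CC)(CC)O[C@]1(C)CC[C@]2(C)CC[C@@H](C(=O)OC)C[C@H]2C1 | intermediate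
17 | methyl (2R,4aS,7R,8aS)-7-hydroxy-4a,7-dimethyldecahydronaphthalene-2-carboxylate | O[C@]1(C)CC[C@]2(C)CC[C@@H](C(=O)OC)C[C@H]2C1 | intermediate
18 | 2-bromo-4-chloro-1-iodobenzene | Clc1ccc(I)c(Br)c1 | starting material
19 | 2-bromo-4-chloro-1-[hydroxy(tosyloxy)iodo]benzene | Cc1ccc(S(=O)(=O)OI(O)c2ccc(Cl)cc2Br)cc1 | intermediate (not isolated)
20 | (2-bromo-4-chlorophenyl)(2,4,6-trimethoxyphenyl)iodonium 4-methylbenzenesulfonate | COc1cc(OC)c([I+]c2ccc(Cl)cc2Br)c(OC)c1.Cc1ccc(S(=O)(=O)[O-])cc1 | intermediate
21 | methyl (2R,4aS,7R,8aS)-7-(2-bromo-4-chlorophenoxy)-4a,7-dimethyldecahydronaphthalene-2-carboxylate | Clc1ccc(O[C@]2(C)CC[C@]3(C)CC[C@@H](C(=O)OC)C[C@H]3C2)c(Br)c1 | intermediate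
22 | 1-(allyloxy)-4-bromobenzene | C=CCOc1ccc(Br)cc1 | starting material
23 | 6-allyl-4-bromocyclohexa-2,4-dien-1-one | O=C1C=CC(Br)=CC1CC=C | intermediate (not isolated)
24 | 2-allyl-4-bromophenol | C=CCc1cc(Br)ccc1O | intermediate
25 | 2-allyl-4-(4,4,5,5-tetramethyl-1,3,2-dioxaborolan-2-yl)phenol | C=CCc1cc(B2OC(C)(C)C(C)(C)O2)ccc1O | intermediate
26 | methyl (2R,4aS,7R,8aS)-7-{[3'-allyl-5-chloro-4'-hydroxy-(1,1'-biphenyl)-2-yl]oxy}-4a,7-dimethyldecahydronaphthalene-2-carboxylate | Clc1ccc(O[C@]2(C)CC[C@]3(C)CC[C@@H](C(=O)OC)C[C@H]3C2)c(-c2ccc(O)c(CC=C)c2)c1 | intermediate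
27 | methyl (2R,4aS,7R,8aS)-7-{[3',5-diallyl-4'-hydroxy-(1,1'-biphenyl)-2-yl]oxy}-4a,7-dimethyldecahydronaphthalene-2-carboxylate | C=CCc1ccc(O[C@]2(C)CC[C@]3(C)CC[C@@H](C(=O)OC)C[C@H]3C2)c(-c2ccc(O)c(CC=C)c2)c1 | intermediate
28 | 1-[(2R,4aS,7R,8aS)-7-{[3',5-diallyl-4'-hydroxy-(1,1'-biphenyl)-2-yl]oxy}-4a,7-dimethyldecahydronaphthalen-2-yl]ethan-1-one | C=CCc1ccc(O[C@]2(C)CC[C@]3(C)CC[C@@H](C(C)=O)C[C@H]3C2)c(-c2ccc(O)c(CC=C)c2)c1 | intermediate (not isolated)
29 | 2-[(2R,4aS,7R,8aS)-7-{[3',5-diallyl-4'-hydroxy-(1,1'-biphenyl)-2-yl]oxy}-4a,7-dimethyldecahydronaphthalen-2-yl]propan-2-ol | C=CCc1ccc(O[C@]2(C)CC[C@]3(C)CC[C@@H](C(C)(C)O)C[C@H]3C2)c(-c2ccc(O)c(CC=C)c2)c1 | target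

**Step count**

Total steps: 19. Longest linear sequence: 15 steps (steps 1–7, 9–12, 14, 17–19, from ketone 1).

**Steps most likely to fail**

1. Step 10. The two chair transition states may be poorly discriminated, since C2 distinguishes the faces only through the axial/equatorial preference of CH3 versus OSiEt3. Some material may leak into the cis-fused manifold, and the electron-poor diene may dimerise by intermolecular cycloaddition during the long heating. The fallback introduces a removable steric directing group on C8; it sets out from aldehyde 10 and returns to the route at ester 16. Ramirez dibromo-olefination of 10 (CBr4, PPh3, Et3N, CH2Cl2) should give triethyl{[(4R)-1,1-dibromo-4,7-dimethylocta-1,7-dien-4-yl]oxy}silane F1. Stille coupling of F1 with stannane 13 (Pd2(dba)3, tri(2-furyl)phosphine) exchanges only the bromine trans to the chain in 1,1-dibromoalkenes and should give methyl (3Z,6R)-3-bromo-6,9-dimethyl-2-methylidene-6-(triethylsilyloxy)deca-3,9-dienoate F2. The bromine on C8, cis to C1, clashes with C2 in any transition state that folds the tether under the diene, a known device for reinforcing trans fusion in decatriene cycloadditions, and the more substituted diene is less prone to dimerise. Heating F2 as in step 10 should give methyl (4aS,7R,8aS)-1-bromo-4a,7-dimethyl-7-(triethylsilyloxy)-3,4,4a,5,6,7,8,8a-octahydronaphthalene-2-carboxylate F3. Hydrogenation of F3 (H2, Pd/C, Et3N, EtOAc) removes the vinylic bromine and saturates the ring, giving 16. The face selectivity still rests on C2 in this variant.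

2. Step 14. The hindered tertiary sodium alkoxide may attack the methyl ester of a second molecule (transesterification, oligomer formation) faster than it undergoes ligand coupling on iodine. The fallback takes the ester out of play; it sets out from hydroxy ester 17 and returns at aryl ether 21. Saponification of 17 (LiOH, THF/H2O) should give (2R,4aS,7R,8aS)-7-hydroxy-4a,7-dimethyldecahydronaphthalene-2-carboxylic acid F4. Double deprotonation of F4 (NaH, 2.2 equiv, THF/DMF) and addition of salt 20 at room temperature should arylate only the alkoxide, because carboxylates react with such salts only under forcing conditions, giving (2R,4aS,7R,8aS)-7-(2-bromo-4-chlorophenoxy)-4a,7-dimethyldecahydronaphthalene-2-carboxylic acid F5. Esterification of F5 with Me3SiCHN2 in toluene/MeOH gives 21.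

3. Step 9. Transmetalation of the hindered α-stannyl acrylate may be slow (protodestannylation, homocoupling), and the diene ester may oligomerise during coupling and isolation. The fallback builds the diene ester by carbonylation instead; it sets out from aldehyde 10 and returns at triene 14. Wittig olefination of 10 with Ph3P=CHC(O)CH3 (toluene, 80 °C) should give (3E,6R)-6,9-dimethyl-6-(triethylsilyloxy)deca-3,9-dien-2-one F6. Kinetic deprotonation of F6 at the methyl group (KN(SiMe3)2, THF, −78 °C) and trapping with PhNTf2 should give (3E,6R)-6,9-dimethyl-6-(triethylsilyloxy)deca-1,3,9-trien-2-yl trifluoromethanesulfonate F7. Palladium-catalysed methoxycarbonylation of F7 (Pd(OAc)2, PPh3, CO, MeOH, Et3N, DMF) gives 14.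

**Further compounds**

F1 | step 10 | triethyl{[(4R)-1,1-dibromo-4,7-dimethylocta-1,7-dien-4-yl]oxy}silane | BrC(Br)=CC[C@](C)(O[Si](CC)(CC)CC)CCC(C)=C
F2 | step 10 | methyl (3Z,6R)-3-bromo-6,9-dimethyl-2-methylidene-6-(triethylsilyloxy)deca-3,9-dienoate | C=C(C(=O)OC)/C(Br)=C/C[C@](C)(O[Si](CC)(CC)CC)CCC(C)=C
F3 | step 10 | methyl (4aS,7R,8aS)-1-bromo-4a,7-dimethyl-7-(triethylsilyloxy)-3,4,4a,5,6,7,8,8a-octahydronaphthalene-2-carboxylate | CC[Si](CC)(CC)O[C@]1(C)CC[C@]2(C)CCC(C(=O)OC)=C(Br)[C@H]2C1
F4 | step 14 | (2R,4aS,7R,8aS)-7-hydroxy-4a,7-dimethyldecahydronaphthalene-2-carboxylic acid | O[C@]1(C)CC[C@]2(C)CC[C@@H](C(=O)O)C[C@H]2C1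
F5 | step 14 | (2R,4aS,7R,8aS)-7-(2-bromo-4-chlorophenoxy)-4a,7-dimethyldecahydronaphthalene-2-carboxylic acid | Clc1ccc(O[C@]2(C)CC[C@]3(C)CC[C@@H](C(=O)O)C[C@H]3C2)c(Br)c1
F6 | step 9 | (3E,6R)-6,9-dimethyl-6-(triethylsilyloxy)deca-3,9-dien-2-one | CC(=O)/C=C/C[C@](C)(O[Si](CC)(CC)CC)CCC(C)=C
F7 | step 9 | (3E,6R)-6,9-dimethyl-6-(triethylsilyloxy)deca-1,3,9-trien-2-yl trifluoromethanesulfonate | C=C(OS(=O)(=O)C(F)(F)F)/C=C/C[C@](C)(O[Si](CC)(CC)CC)CCC(C)=C
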